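The plan rests on disconnecting the two methyl groups that flank the C1'–C2' bond of the cyclopentane ring. C1' (quaternary), C2' (gem-dimethyl) and C3' (CHBr) map onto the β-, α- and carbonyl carbons of a cyclopentanone. The key step exploits this: chiral copper catalysis adds methyl from AlMe3 to the β-carbon of the achiral enone 8, 3-(benzyloxymethyl)cyclopent-2-enone, and MeI alkylates the regiodefined enolate in the same flask. The CH2O carbon of 8 later becomes C3 of ring A. It is turned into a 2-substituted butadiene, whose Diels–Alder reaction with (R)-2,4-dimethylcyclohexenone builds rings A and B. Late oxidation and a double invertive bromination finish the target.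

Key step: step 3

Remark on locants: all intermediates carry the locants of the target (ring A: C1, C2, C3, C4, C4a, C8a; ring B: C4a, C5, C6, C7, C8, C8a; cyclopentane: C1'–C5'). α is the decalin face that bears the C8a methyl group and β is the opposite face.
Remark on the chemistry: the sense of induction of ligand L* in step 3 is assumed; should it give the 3R series, the antipodal ligand is used.

Step 1
Reactants: 1 tributyltin hydride; 2 benzyl chloromethyl ether
Product: 4 tributyl[(benzyloxy)methyl]stannane, via tributylstannyllithium 3 (not isolated)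
Conditions: LiN(i-Pr)2, THF, 0 °C; then 2, −78 °C → rt
Reagents that add atoms: none
Why: Deprotonation of the tin hydride gives the stannyl anion, which displaces chloride from the activated α-chloro ether in a simple SN2 alkylation that creates no stereocentre.

Step 2
Reactants: 4 tributyl[(benzyloxy)methyl]stannane; 5 3-ethoxycyclopent-2-en-1-one
Product: 8 3-[(benzyloxy)methyl]cyclopent-2-en-1-one, via (benzyloxy)methyllithium 6 (not isolated), via lithium carbinolate adduct 7 (not isolated)
Conditions: n-BuLi, THF, −78 °C; 5, −78 → 0 °C; then 1 M HCl, rt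
Reagents that add atoms: water, O
Why: Tin–lithium exchange liberates the α-alkoxy organolithium, this adds 1,2 to the vinylogous ester, and aqueous acid completes a Stork–Danheiser transposition (ionisation of the tertiary allylic alcohol, hydrolysis of the enol ether) that places the CH2OBn arm on the β-carbon of the new enone.

Step 3
Reactants: 8 3-[(benzyloxy)methyl]cyclopent-2-en-1-one; 9 trimethylaluminium; 10 iodomethane
Product: 13 (2R,3S)-3-[(benzyloxy)methyl]-2,3-dimethylcyclopentan-1-one, via dimethylaluminium enolate 11 (not isolated), via lithium trimethylaluminate enolate 12 (not isolated)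
Conditions: Cu(OTf)2 (5 mol %), L* = O,O'-(biphenyl-2,2'-diyl) N,N-bis[(S)-1-(2-naphthyl)ethyl]phosphoramidite (10 mol %), AlMe3, Et2O, −30 °C; then MeLi, THF–DMPU, −30 °C; MeI, → 0 °C
Reagents that add atoms: trimethylaluminium, C[Al](C)C; iodomethane, CI
Why: AlMe3 transfers methyl to the phosphoramidite-bound copper centre, and the resulting methylcopper species binds the aluminium-activated enone as a π-complex and delivers methyl to the β-carbon (C1'–CH3), which leaves the dimethylaluminium enolate 11 with its double bond fixed between C3' and C2'. MeLi turns this poorly nucleophilic enolate into the aluminate 12, and MeI alkylates it at C2' by SN2 (C2'–CH3). The closest known reaction type is the copper-catalysed enantioselective conjugate addition of trialkylaluminium reagents to β-substituted cycloalkenones with tandem alkylation of the enolate; no ring is closed. C1' (3S in 13) is controlled by the chiral ligand, which leaves only one enone face open to the copper reagent, whereas C2' (2R) follows substrate control, MeI entering anti to the larger CH2OBn arm, and is erased again in step 4. The step needs 1,4- instead of 1,2-addition, which the soft copper nucleophile secures, and alkylation at the hindered C2' instead of C4', which is secured because the enolate is born regiodefined and is trapped before proton transfer can move it.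

Step 4
Reactants: 13 (2R,3S)-3-[(benzyloxy)methyl]-2,3-dimethylcyclopentan-1-one
Product: 14 {[(3S)-3-[(benzyloxy)methyl]-2,3-dimethylcyclopent-1-en-1-yl]oxy}trimethylsilane
Conditions: Me3SiCl, Et3N, DMF, 120 °C
Reagents that add atoms: chlorotrimethylsilane, C[Si](C)(C)Cl
Why: Silylation under equilibrating conditions (amine hydrochloride, heat) should converge on the more substituted, thermodynamically favoured C2'=C3' silyl enol ether, which erases the irrelevant C2' centre and marks the hindered α-carbon for the next alkylation, while any C3'=C4' isomer can be separated and hydrolysed back to 13.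

Step 5
Reactants: 14 {[(3S)-3-[(benzyloxy)methyl]-2,3-dimethylcyclopent-1-en-1-yl]oxy}trimethylsilane; 10 iodomethane
Product: 16 (3S)-3-[(benzyloxy)methyl]-2,2,3-trimethylcyclopentan-1-one, via lithium enolate 15 (not isolated)
Conditions: MeLi, THF, 0 °C; then MeI, DMPU, −78 → 0 °C
Reagents that add atoms: iodomethane, CI
Why: Cleavage of the Si–O bond by MeLi releases the lithium enolate without positional scrambling, and its SN2 methylation with the smallest possible electrophile completes the C2' gem-dimethyl carbon beside the untouched C1' stereocentre (regiospecific enolate alkylation via a silyl enol ether).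

Step 6
Reactants: 16 (3S)-3-[(benzyloxy)methyl]-2,2,3-trimethylcyclopentan-1-one
Product: 17 (1S,3S)-3-[(benzyloxy)methyl]-2,2,3-trimethylcyclopentan-1-ol
Conditions: (R)-2-methyl-CBS-oxazaborolidine (20 mol %), BH3·SMe2, THF, −20 °C; MeOH, then aqueous work-up
Reagents that add atoms: none
Why: The Corey–Bakshi–Shibata reduction distinguishes the quaternary C2' flank from the C4' methylene flank, so the (R)-catalyst should deliver hydride to the face that bears the CH2OBn arm and give the 3'S alcohol (OH cis to the C1' methyl group), while ketone of the minor enantiomeric series ends up as a separable diastereomer.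

Step 7
Reactants: 17 (1S,3S)-3-[(benzyloxy)methyl]-2,2,3-trimethylcyclopentan-1-ol
Product: 18 {[(1S,3S)-3-[(benzyloxy)methyl]-2,2,3-trimethylcyclopentyl]oxy}(tert-butyl)dimethylsilane
Conditions: TBSOTf, 2,6-lutidine, CH2Cl2, 0 °C → rt
Reagents that add atoms: tert-butyldimethylsilyl triflate, CC(C)(C)[Si](C)(C)OS(=O)(=O)C(F)(F)F
Why: The highly electrophilic silyl triflate silylates even this neopentyl-type secondary alcohol, and the ether shields the C3' oxygen from the oxidation, the basic homologation and the aluminium Lewis acid to come.

Step 8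
Reactants: 18 {[(1S,3S)-3-[(benzyloxy)methyl]-2,2,3-trimethylcyclopentyl]oxy}(tert-butyl)dimethylsilane
Product: 19 [(1S,3S)-3-{[tert-butyl(dimethyl)silyl]oxy}-1,2,2-trimethylcyclopentyl]methanol
Conditions: H2 (1 atm), Pd/C, EtOAc, rt
Reagents that add atoms: none
Why: Catalytic hydrogenolysis cleaves only the benzylic C–O bond, since the molecule holds no alkene, halide or other reducible group at this stage.

Step 9
Reactants: 19 [(1S,3S)-3-{[tert-butyl(dimethyl)silyl]oxy}-1,2,2-trimethylcyclopentyl]methanol
Product: 20 (1S,3S)-3-{[tert-butyl(dimethyl)silyl]oxy}-1,2,2-trimethylcyclopentane-1-carbaldehyde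
Conditions: Dess–Martin periodinane, CH2Cl2, rt
Reagents that add atoms: none
Why: Dess–Martin oxidation stops cleanly at the aldehyde, which has no α-hydrogen and therefore cannot epimerise at C1' or enolise.

Step 10
Reactants: 20 (1S,3S)-3-{[tert-butyl(dimethyl)silyl]oxy}-1,2,2-trimethylcyclopentane-1-carbaldehyde
Product: 21 tert-butyl{[(1S,3R)-3-ethynyl-2,2,3-trimethylcyclopentyl]oxy}dimethylsilane
Conditions: dimethyl (1-diazo-2-oxopropyl)phosphonate, K2CO3, MeOH, rt
Reagents that add atoms: dimethyl (1-diazo-2-oxopropyl)phosphonate, COP(=O)(OC)C(=[N+]=[N-])C(C)=O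
Why: In the Ohira–Bestmann version of the Seyferth–Gilbert homologation the diazomethylphosphonate anion formed by methanolysis adds to the non-enolisable aldehyde, and loss of phosphate and N2 followed by a 1,2-hydride shift gives the terminal alkyne, in which the former CH2O carbon (C3) already carries its multiple bond.

Step 11
Reactants: 21 tert-butyl{[(1S,3R)-3-ethynyl-2,2,3-trimethylcyclopentyl]oxy}dimethylsilane; 22 ethylene
Product: 23 tert-butyl{[(1S,3R)-3-(buta-1,3-dien-2-yl)-2,2,3-trimethylcyclopentyl]oxy}dimethylsilane
Conditions: ethylene (1 atm), second-generation Grubbs catalyst (10 mol %), toluene, 80 °C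
Reagents that add atoms: ethylene, C=C
Why: Cross enyne metathesis with ethylene places one CH2 on each alkyne carbon and gives the 2-substituted buta-1,3-diene (C4=C3–C2=C1) without touching a stereocentre, ethylene keeping the ruthenium methylidene alive and suppressing homocoupling of the diene.

Step 12
Reactants: 24 propanal; 25 pent-1-en-3-one
Product: 26 (2R)-2-methyl-5-oxoheptanal
Conditions: (S)-2-[methoxy(diphenyl)methyl]pyrrolidine (5 mol %), ethyl 3,4-dihydroxybenzoate (20 mol %), neat, 4 °C
Reagents that add atoms: none
Why: Enamine-catalysed Michael addition in which the diphenyl(methoxy)methyl group shields one face of the E-enamine of propanal, so that the vinyl ketone is attacked from the open face and the methyl-bearing centre (future C5) should be formed as R.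

Step 13
Reactants: 26 (2R)-2-methyl-5-oxoheptanal
Product: 27 (4R)-2,4-dimethylcyclohex-2-en-1-one
Conditions: LiOH, i-PrOH, rt
Reagents that add atoms: none
Why: The intramolecular aldol condensation can close only the six-membered ring (ethyl CH2 onto the aldehyde), and the mild hydroxide conditions dehydrate the aldol quickly, after which the stereocentre is γ to the carbonyl group and no longer prone to racemisation.

Step 14
Reactants: 23 tert-butyl{[(1S,3R)-3-(buta-1,3-dien-2-yl)-2,2,3-trimethylcyclopentyl]oxy}dimethylsilane; 27 (4R)-2,4-dimethylcyclohex-2-en-1-one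
Product: 28 cis-fused 5α,8aα-dimethyl-4aαH-octal-2-en-8-one bearing the silyloxycyclopentyl group of 23 at C3
Conditions: EtAlCl2 (0.5 equiv relative to 27), CH2Cl2, −20 °C → rt
Reagents that add atoms: none
Why: Lewis-acid-promoted Diels–Alder reaction of a 2-methylcycloalkenone in which the tert-alkyl group holds diene 23 in the s-cis form, its more nucleophilic terminus C4 bonds to the enone β-carbon C4a ("para" orientation, cyclopentyl group on C3), suprafacial addition gives the cis ring fusion, and approach anti to the C5 methyl group sets C8a (CH3 α) and C4a (H α).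

Step 15
Reactants: 28 cis-fused 5α,8aα-dimethyl-4aαH-octal-2-en-8-one bearing the silyloxycyclopentyl group of 23 at C3
Product: 30 cis-fused 5α,8aα-dimethyl-4aαH-octal-3-ene-2,8-dione bearing the silyloxycyclopentyl group at C3, via allylic hydroperoxide 29 (not isolated)
Conditions: O2, tetraphenylporphyrin (cat.), visible light, Ac2O, pyridine, DMAP (cat.), CH2Cl2, 0 °C → rt
Reagents that add atoms: oxygen, O=O
Why: Schenck ene reaction followed by acylative dehydration of the hydroperoxide (Kornblum–DeLaMare-type elimination), in which singlet oxygen bonds to the open C2 and takes an allylic hydrogen from C4, the only hydrogen-bearing group geminal to the bulky cyclopentyl substituent, so that the alkene moves to C3=C4 and the transient C2 centre is lost on formation of the enone.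

Step 16
Reactants: 30 cis-fused 5α,8aα-dimethyl-4aαH-octal-3-ene-2,8-dione bearing the silyloxycyclopentyl group at C3
Product: 31 cis-fused 8β-hydroxy-5α,8aα-dimethyl-4aαH-octal-3-en-2-one bearing the silyloxycyclopentyl group at C3
Conditions: NaBH4, MeOH–CH2Cl2, −78 → −40 °C
Reagents that add atoms: none
Why: Borohydride reduces the saturated C8 ketone faster than the conjugated and α-branched C2 enone, as is usual for angularly methylated octalindiones, and axial delivery from the convex α face of the cis-fused bicycle (ring A covers the β face) should give the 8β alcohol.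

Step 17
Reactants: 31 cis-fused 8β-hydroxy-5α,8aα-dimethyl-4aαH-octal-3-en-2-one bearing the silyloxycyclopentyl group at C3
Product: 32 8β-hydroxy-5,8aα-dimethyl linear dienone (C2=O; C3=C4; C4a=C5) bearing the silyloxycyclopentyl group at C3
Conditions: chloranil, t-BuOH, reflux
Reagents that add atoms: none
Why: Quinone dehydrogenation through the extended dienol (hydride abstraction from C5–H), the reaction that turns steroidal 4-en-3-ones into 4,6-dien-3-ones, can give only the linear C3=C4–C4a=C5 dienone because C8a carries no hydrogen, and it deletes the auxiliary centres C4a and C5 while C8 and C8a stay.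

Step 18
Reactants: 32 8β-hydroxy-5,8aα-dimethyl linear dienone bearing the silyloxycyclopentyl group at C3
Product: 33 3'S,8β-diol of the linear dienone
Conditions: HF·pyridine, THF, 0 °C → rt
Reagents that add atoms: none
Why: Fluoride-driven cleavage of the Si–O bond under mildly acidic conditions frees the C3' alcohol without enolising the dienone.

Step 19
Reactants: 33 3'S,8β-diol of the linear dienone
Product: 34 3'R,8α-dibromide of the linear dienone
Conditions: CBr4, PPh3, toluene, 70 °C
Reagents that add atoms: tetrabromomethane, BrC(Br)(Br)Br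
Why: Twofold Appel reaction in which each alcohol is activated as an alkoxyphosphonium ion and displaced by bromide with inversion (SN2) in a non-ionising solvent, which turns the 3'S alcohol into the 3'R bromide (cis to the decalin) and the axial 8β alcohol into the equatorial 8α bromide, a transformation known for cyclic secondary alcohols next to a quaternary carbon.

Step 20
Reactants: 34 3'R,8α-dibromide of the linear dienone
Product: 35 4aβ,5β-epoxide of dibromide 34 (enone C2=O and C3=C4 retained)
Conditions: mCPBA, CH2Cl2, 0 °C
Reagents that add atoms: 3-chloroperbenzoic acid, OOC(=O)c1cccc(Cl)c1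
Why: Prilezhaev epoxidation picks the electron-richer tetrasubstituted γ,δ-alkene C4a=C5 over the acceptor-bound and shielded C3=C4 bond, and the axial C8a methyl group blocks the α face, so the oxirane should form on the β face.

Step 21
Reactants: 35 4aβ,5β-epoxide of dibromide 34
Product: 36 (4aR,5R,8S,8aS)-8-bromo-3-[(1R,3R)-3-bromo-1,2,2-trimethylcyclopentyl]-4a,5-dihydroxy-5,8a-dimethyl-4a,5,6,7,8,8a-hexahydronaphthalen-2(1H)-one
Conditions: HClO4 (cat.), THF–H2O, 0 °C → rt
Reagents that add atoms: water, O
Why: Acid-catalysed epoxide hydrolysis obeys the Fürst–Plattner rule, water attacking the tertiary C5 (not C4a, whose cationic character is disfavoured by the enone) from the α face with inversion, which leaves the C4a–O bond intact and gives the trans-diaxial 4aβ,5α-diol of the target.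

Compound list
1 | tributyltin hydride | CCCC[SnH](CCCC)CCCC | starting material
2 | benzyl chloromethyl ether | ClCOCc1ccccc1 | starting material
3 | tributylstannyllithium | [Li][Sn](CCCC)(CCCC)CCCC | intermediate
4 | tributyl[(benzyloxy)methyl]stannane | CCCC[Sn](CCCC)(CCCC)COCc1ccccc1 | intermediate
5 | 3-ethoxycyclopent-2-en-1-one | CCOC1=CC(=O)CC1 | starting material
6 | (benzyloxy)methyllithium | [Li]COCc1ccccc1 | intermediate
7 | lithium 1-[(benzyloxy)methyl]-3-ethoxycyclopent-2-en-1-olate (racemic; centre lost in the same flask) | [Li]OC1(COCc2ccccc2)C=C(OCC)CC1 | intermediate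
8 | 3-[(benzyloxy)methyl]cyclopent-2-en-1-one | O=C1CCC(COCc2ccccc2)=C1 | intermediate
9 | trimethylaluminium | C[Al](C)C | starting material
10 | iodomethane | CI | starting material
11 | dimethylaluminium (3S)-3-[(benzyloxy)methyl]-3-methylcyclopent-1-en-1-olate | C[Al](C)OC1=C[C@@](C)(COCc2ccccc2)CC1 | intermediate
12 | lithium trimethylaluminate of the same enolate | [Li+].C[Al-](C)(C)OC1=C[C@@](C)(COCc2ccccc2)CC1 | intermediate
13 | (2R,3S)-3-[(benzyloxy)methyl]-2,3-dimethylcyclopentan-1-one | O=C1CC[C@](C)(COCc2ccccc2)[C@H]1C | intermediate
14 | {[(3S)-3-[(benzyloxy)methyl]-2,3-dimethylcyclopent-1-en-1-yl]oxy}trimethylsilane | C[Si](C)(C)OC1=C(C)[C@@](C)(COCc2ccccc2)CC1 | intermediate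
15 | lithium (3S)-3-[(benzyloxy)methyl]-2,3-dimethylcyclopent-1-en-1-olate | [Li]OC1=C(C)[C@@](C)(COCc2ccccc2)CC1 | intermediate
16 | (3S)-3-[(benzyloxy)methyl]-2,2,3-trimethylcyclopentan-1-one | CC1(C)C(=O)CC[C@]1(C)COCc2ccccc2 | intermediate
17 | (1S,3S)-3-[(benzyloxy)methyl]-2,2,3-trimethylcyclopentan-1-ol | CC1(C)[C@@H](O)CC[C@]1(C)COCc2ccccc2 | intermediate
18 | {[(1S,3S)-3-[(benzyloxy)methyl]-2,2,3-trimethylcyclopentyl]oxy}(tert-butyl)dimethylsilane | CC1(C)[C@@H](O[Si](C)(C)C(C)(C)C)CC[C@]1(C)COCc2ccccc2 | intermediate
19 | [(1S,3S)-3-{[tert-butyl(dimethyl)silyl]oxy}-1,2,2-trimethylcyclopentyl]methanol | CC1(C)[C@@H](O[Si](C)(C)C(C)(C)C)CC[C@]1(C)CO | intermediate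
20 | (1S,3S)-3-{[tert-butyl(dimethyl)silyl]oxy}-1,2,2-trimethylcyclopentane-1-carbaldehyde | CC1(C)[C@@H](O[Si](C)(C)C(C)(C)C)CC[C@]1(C)C=O | intermediate
21 | tert-butyl{[(1S,3R)-3-ethynyl-2,2,3-trimethylcyclopentyl]oxy}dimethylsilane | CC1(C)[C@@H](O[Si](C)(C)C(C)(C)C)CC[C@]1(C)C#C | intermediate
22 | ethylene | C=C | starting material
23 | tert-butyl{[(1S,3R)-3-(buta-1,3-dien-2-yl)-2,2,3-trimethylcyclopentyl]oxy}dimethylsilane | CC1(C)[C@@H](O[Si](C)(C)C(C)(C)C)CC[C@]1(C)C(=C)C=C | intermediate
24 | propanal | CCC=O | starting material
25 | pent-1-en-3-one | CCC(=O)C=C | starting material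
26 | (2R)-2-methyl-5-oxoheptanal | CCC(=O)CC[C@@H](C)C=O | intermediate
27 | (4R)-2,4-dimethylcyclohex-2-en-1-one | C[C@@H]1CCC(=O)C(C)=C1 | intermediate
28 | cis-fused Diels–Alder adduct: C2=C3 alkene, C8 ketone, C8a-CH3 α, C4a-H α, C5-CH3 α, silyloxycyclopentyl group at C3 | CC1(C)[C@@H](O[Si](C)(C)C(C)(C)C)CC[C@]1(C)C1=CC[C@]2(C)C(=O)CC[C@@H](C)[C@@H]2C1 | intermediate
29 | C2 allylic hydroperoxide with C3=C4 alkene (C2 configuration not defined; lost in the same flask) | CC1(C)[C@@H](O[Si](C)(C)C(C)(C)C)CC[C@]1(C)C1=C[C@H]2[C@H](C)CCC(=O)[C@@]2(C)CC1OO | intermediate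
30 | cis-fused enedione: C2 enone (C3=C4), C8 ketone, C8a-CH3 α, C4a-H α, C5-CH3 α | CC1(C)[C@@H](O[Si](C)(C)C(C)(C)C)CC[C@]1(C)C1=C[C@H]2[C@H](C)CCC(=O)[C@@]2(C)CC1=O | intermediate
31 | cis-fused 8β-hydroxy enone | CC1(C)[C@@H](O[Si](C)(C)C(C)(C)C)CC[C@]1(C)C1=C[C@H]2[C@H](C)CC[C@@H](O)[C@@]2(C)CC1=O | intermediate
32 | 8β-hydroxy linear dienone (C3=C4, C4a=C5), C3'-OTBS | CC1(C)[C@@H](O[Si](C)(C)C(C)(C)C)CC[C@]1(C)C1=CC2=C(C)CC[C@@H](O)[C@@]2(C)CC1=O | intermediate
33 | 3'S,8β-dihydroxy linear dienone | CC1(C)[C@@H](O)CC[C@]1(C)C1=CC2=C(C)CC[C@@H](O)[C@@]2(C)CC1=O | intermediate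
34 | 3'R,8α-dibromo linear dienone | CC1(C)[C@H](Br)CC[C@]1(C)C1=CC2=C(C)CC[C@H](Br)[C@@]2(C)CC1=O | intermediate
35 | 4aβ,5β-epoxy-3'R,8α-dibromo enone | CC1(C)[C@H](Br)CC[C@]1(C)C1=C[C@]23O[C@@]2(C)CC[C@H](Br)[C@@]3(C)CC1=O | intermediate
36 | (4aR,5R,8S,8aS)-8-bromo-3-[(1R,3R)-3-bromo-1,2,2-trimethylcyclopentyl]-4a,5-dihydroxy-5,8a-dimethyl-4a,5,6,7,8,8a-hexahydronaphthalen-2(1H)-one | CC1(C)[C@H](Br)CC[C@]1(C)C1=C[C@]2(O)[C@](C)(O)CC[C@H](Br)[C@@]2(C)CC1=O | target

Total step count: 21. Longest linear sequence: 19 (steps 1–11 and 14–21; steps 12 and 13 form the short dienophile branch).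

Steps most likely to fail

1. Step 19 (twofold bromination).
- **What may go wrong:** at C8 the alkoxyphosphonium ion may lose the anti-periplanar proton from C7, or suffer a 1,2-methyl shift from C8a, faster than bromide can reach the neopentyl-type carbon. The two centres may also react at very different rates, so that forcing conditions are needed.
- **Fallback:** activation and displacement are separated. It sets out from 33. ClCH2SO2Cl and pyridine at 0 °C convert both alcohols into the isolable bis(chloromethanesulfonate) F1. This leaving group is reactive yet little prone to ionisation. It is then displaced with LiBr in DMF at 50 °C, with inversion at C3' and C8, and the route is rejoined at 34.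

2. Step 14 (Diels–Alder reaction).
- **What may go wrong:** slow cycloaddition of the trisubstituted enone may let Lewis-acid-induced oligomerisation of the diene take over. The higher temperature then needed would erode the facial selectivity. The syn adduct has to be removed at the stage of 28 in any case.
- **Fallback:** the neutral dienophile is replaced by a cationic one. It sets out from 27. 1,2-Bis(trimethylsilyloxy)ethane and catalytic TMSOTf at −78 °C give, without a shift of the double bond, the dioxolane (8R)-6,8-dimethyl-1,4-dioxaspiro[4.5]dec-6-ene F2. Catalytic TMSOTf ionises it to a vinyl oxocarbenium ion, which adds diene 23 at −78 °C in an ionic Diels–Alder reaction with the same regiochemical and facial sense. This gives the ethylene ketal of the adduct F3. Pyridinium tosylate in aqueous acetone hydrolyses the ketal, and the route is rejoined at 28.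

3. Step 21 (epoxide hydrolysis).
- **What may go wrong:** proton loss from C6 or from the C5 methyl group of the opening oxirane (formation of an allylic alcohol), or a pinacol-type shift, may outrun capture by water at the tertiary centre.
- **Fallback:** a stronger oxygen nucleophile is used and corrected afterwards. It sets out from 35. Ethereal H2O2 with catalytic H3PMo12O40 opens the oxirane at C5 with inversion (perhydrolysis of an epoxide) to the 4aβ-hydroxy-5α-hydroperoxide F4. PPh3 then reduces the O–O bond, and the route is rejoined at 36.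

Further compounds
F1 | step 19 | bis(chloromethanesulfonate) of diol 33 (3'S,8β) | CC1(C)[C@@H](OS(=O)(=O)CCl)CC[C@]1(C)C1=CC2=C(C)CC[C@@H](OS(=O)(=O)CCl)[C@@]2(C)CC1=O
F2 | step 14 | (8R)-6,8-dimethyl-1,4-dioxaspiro[4.5]dec-6-ene | C[C@@H]1CCC2(OCCO2)C(C)=C1
F3 | step 14 | C8 ethylene ketal of adduct 28 | CC1(C)[C@@H](O[Si](C)(C)C(C)(C)C)CC[C@]1(C)C1=CC[C@]2(C)C3(OCCO3)CC[C@@H](C)[C@@H]2C1
F4 | step 21 | 4aβ-hydroxy-5α-hydroperoxy analogue of 36 | CC1(C)[C@H](Br)CC[C@]1(C)C1=C[C@]2(O)[C@](C)(OO)CC[C@H](Br)[C@@]2(C)CC1=O
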